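## Structural features

The target is a tetracyclic diterpenoid acetate on a labdane skeleton. A cis-fused decalin (ring A: C1–C5, C10; ring B: C5–C10) shares C9 as a spiro atom with a tetrahydrofuran (ring C: O, C9, C11, C12, C13), and C13 is a second spiro atom shared with a 2,3-dihydrofuran (ring D: C13, C14=C15, O, C16). Ring B is oxidised at four consecutive carbons: C6 is a ketone, C7 carries a secondary hydroxyl, C8 a methyl group and a tertiary acetate, C9 the ether oxygen. Five stereocentres are contiguous (C5, C10, C9, C8, C7), three of them fully substituted and adjacent (C8, C9, C10); the sixth, C13, is remote and tied to C9 only through the ether oxygen and the C11–C12 tether. With β as the face of the C10 methyl group, H5 and the C7 hydroxyl are β, while the C8 acetate and the C9 oxygen are both α (cis to each other, trans to the C7 hydroxyl). The fragile groups are the cyclic enol ether C14=C15 (acid, electrophilic oxidants), the β-acetoxy ketone (loss of acetate toward a 7-en-6-one), the α-ketol (ketol shift, acetyl migration) and H5 next to the ketone in a cis-decalin (epimerisation to the trans series). The real difficulty is to dioxygenate the congested C8–C9–C10 array cis and to fix the remote spiro centre C13 relative to C9, where no ordinary substrate bias operates. The key step uses two facts: O8 and O9 are cis on ring B, and on ring C the substituents C8 (on C9) and C14 (on C13) are cis. This is the pattern that results when a metal diolate of an 8,9-diol adds across a C13=C14 double bond.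

## Logic of the disconnections

32 to 31: the C14–H bond is traced back to a C14–O triflate. The enol ether cannot survive the acid and the electrophilic oxidants that ring B needs, whereas a vinyl triflate is inert to both. The gain is that the most fragile group appears in the last step; the demand is a neutral reduction that leaves the ketol and the β-acetoxy ketone alone.

31 to 28: the C7–O bond is cut. C7 is the only position activated by the C6 carbonyl that can enolise, since C5 is tertiary and shielded. One stereocentre and the ketol are removed; the forward step must oxidise C6=C7 from the β face without ever forming a free enolate next to the 8-acetate.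

28 to 27 to 26: the C6 carbonyl is returned to a silyl-protected carbinol. The C6 oxygen must pass masked through the organometallic, hydride and osmium steps, where a ketone would be a β-hydroxy ketone under acid. The demand is a desilylation that spares acetate and triflate.

26 to 24 to 23: the acetyl–O8 and triflyl–O14 bonds are cut and the C14 ketone is returned to the carbinol. The tertiary 8-hydroxyl has to be free in the key step and is acylated afterwards as its alkoxide; the C14 carbinol that the key step creates becomes a ketone that can enolise only toward C15. The demand is that sulfonylation chooses the enolate over the hindered alkoxide.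

23 to 22 (key disconnection): O9–C13 and C14–O are cut, which opens ring C and removes C13 and C14 as stereocentres. What remains is a decalin cis-diol with a simple dihydrofuranylethyl chain. The forward step needs a hindered di-tertiary diol to chelate osmium, 5-exo closure at a fully substituted alkene carbon, and no competing alkene. For that reason 22 carries a saturated ring A, a silyl ether (not a ketone) at C6, and no other free hydroxyl.

22 to 21 to 20: C7–H is traced to the C7–O bond of an epoxide, and the epoxide to the C7=C8 alkene. The 9α-hydroxyl directs the 8-oxygen to the same face, which gives the cis-diol. The demands are chemoselectivity over the side-chain alkene and hydride attack at the hindered secondary C7.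

20 to 11 + 18: the C9–C11 bond is cut. All six side-chain carbons are attached and C9 is created in one convergent step. The nucleophile must add 1,2 to a neopentyl enone from the β face.

18 to 17 to 15 to 14 to 12 + 13: the bromide comes from the alcohol, the alcohol from hydroboration of a vinyl group, the vinyl-dihydrofuran from an enyne by ring-closing metathesis (ring D and the C12–C13 connection in one step), and the enyne from an ether C–O bond. The demand is hydroboration of the vinyl group only.

11 to 10 to 8: the C6–O bond is cut. C6 is the γ-position of the C9 enone, so the oxygen can be introduced through the dienol ether. The demand is γ- over α-oxidation.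

8 to 7 to 6: the C3–C4 bond is cut and one C4 methyl is returned to the methylene of an isopropenyl group. Ring A closes by carbopalladation and the gem-dimethyl carbon appears in the same step. The two arms must be cis, and the ring A alkene must be hydrogenated in the presence of the enone.

6 to 5 to 4 + 3, and 3 to 2 to 1: the C10–methyl and C10–C1 bonds are cut to two enolate alkylations of 4, whose stereocentre becomes C5. The order (arm first, methyl second) fixes C10 so that the arm is cis to the isopropenyl group. 3 is the bromide of the alcohol 2, which comes from the ester 1.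

## Other disconnections considered

Alternative 1: Rings A and B are cut at C1–C10 and C4–C5, leading back to the quinone A1 (2,6-dimethyl-1,4-benzoquinone) and the diene A2 (4-methylpenta-1,3-diene). Forward, a chiral oxazaborolidinium acid on the C6 carbonyl would promote [4+2] addition across C5=C10 and give the cis-fused ene-dione A3.
- In its favour: one catalytic step would assemble every carbon of the decalin, set C5 and C10 cis by suprafacial addition, and deliver both carbonyls and the C7=C8 bond with its methyl group.
- Against it here: the reacting terminus of A2 is fully substituted and carries a Z-methyl group, so the s-cis conformer is scarce and the C4–C5 bond joins two hindered carbons. The diene is also prone to acid-induced isomerisation. A3 then offers two conjugated ketones that must be differentiated before C9 can be alkylated, with H5 epimerisable next to C6.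
- Comparison: on step economy the alternative is the better plan, because A3 would stand roughly where 11 stands after eight steps, and it supplies the C6 oxygen without a separate oxidation. On mechanism the chosen route is safer, since its ring closure is an intramolecular carbopalladation whose regiochemistry is fixed by the tether. On structure the two are equal in what they leave open: neither touches the 8,9-dioxygenation or C13, so A3 would still pass through a diol of the type of 22 and the same osmium step. Stereochemical security is equal or slightly on the side of the chosen route, which takes C5 from the chiral pool.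

Alternative 2: The cut is C4–C5 and C9–C10, back to the acyclic Z-configured β-keto ester A4. Forward, SnCl4 activated by a chiral binaphthol would protonate the terminal alkene, and the cation would be relayed through the Z-alkene to the enol, giving the cis-fused bicyclic keto ester A5.
- In its favour: A4 should be available in two operations from a neryl halide and an acetoacetate dianion. Two rings and three stereocentres would form at once, and the Z-geometry translates into the cis fusion. The ester carbon is C11, so the first side-chain carbon is attached without a hindered ketone addition. On this point, and in the ease of hydroxylating C9 between two carbonyls, the alternative is the equal or the better of the chosen plan.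
- Against it here: A5 has no function at C6 or C7, so the keto-ol of ring B would need oxidation of unactivated methylenes. Z-alkenes are the less well-behaved substrates of proton-initiated enantioselective cyclisations, and a β-keto ester is a weak terminator. The ester would also have to be extended by five carbons.
- Comparison: the skeleton would be reached in fewer steps (better), but the ring B oxidation pattern, which the carvone enone provides through C7=C8 and the γ-position C6, would cost more than is saved. Mechanistically a cationic cascade is less predictable than stepwise alkylation and palladium closure.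

Alternative 3: Here C1–C10 is formed and C3–C8 broken. The cis-decalin A7 is traced to the bicyclo[2.2.2]octenol A6, whose potassium alkoxide would rearrange by an anionic oxy-Cope shift.
- In its favour: the step is pericyclic and stereospecific, and the cis fusion is imposed by the bicyclic frame. A7 already carries the C6 and C7 oxygens as a β,β-acetonide with C7 as in the target. On this point the alternative is better than the chosen plan, whose C7 hydroxylation (step 21) is its least secure stereochemical event.
- Against it here: A6 is a densely substituted, enantiopure bicycle that needs its own synthesis. The C3 ketone is extraneous and must be removed. C9 of A7 is an alkene CH without C11, so both the C9–C11 bond and the C9 oxygen would have to be installed at a trisubstituted alkene, presumably through a C9 ketone. The 6-hydroxyl would later have to be oxidised next to the 7-hydroxyl.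
- Comparison: the key step itself is the equal or the better in mechanistic reliability. Structurally it is better at C6/C7 and worse at C3 and C9. In step economy it is probably worse because of the supply of A6 and the corrective steps. Like the other two, it leaves C13 to the osmium cyclisation.

Key step: step 16

**Remarks (assumptions)**

- Labdane numbering is used throughout; β is the face of ring B that carries the C10 methyl group, α the opposite face.
- Ring carbons C1–C6 of carvone become C9, C8, C7, C6, C5 and C10. On checking, the C5 configuration of (S)-carvone is the one required, and the configurations of diol 22 and ether 23 agree with the target at C5, C8, C9, C10 and C13, so no structure needed correction.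
- Compound 5 forms as a mixture of epimers at the new centre; the trans isomer is drawn and both converge in step 4.
- The 6β configuration of 10 is the expected one and has no bearing on the target, because C6 becomes a ketone in step 20.

## Steps

Step 1
Reactants: 1 ethyl (Z)-3-iodoprop-2-enoate
Product: 2 (Z)-3-iodoprop-2-en-1-ol
Conditions: i-Bu2AlH (2.2 equiv), CH2Cl2, −78 → 0 °C; aq. KNaC4H4O6
Reagents that add atoms: none
Why: Aluminium hydride reduction of an α,β-unsaturated ester stops at the allylic alcohol by 1,2-delivery of hydride; the Z-iodoalkene is inert at low temperature and keeps its geometry.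

Step 2
Reactants: 2 (Z)-3-iodoprop-2-en-1-ol
Product: 3 (Z)-3-bromo-1-iodoprop-1-ene
Conditions: CBr4, PPh3, CH2Cl2, 0 °C
Reagents that add atoms: tetrabromomethane, BrC(Br)(Br)Br
Why: Appel bromination of a primary allylic alcohol through the alkoxyphosphonium salt; the conditions are neutral, so the Z-iodoalkene is not isomerised.

Step 3
Reactants: 4 (S)-(+)-carvone; 3 (Z)-3-bromo-1-iodoprop-1-ene
Product: 5 (S)-carvone alkylated at C6 with a (Z)-3-iodoprop-2-enyl group (epimers at C6; trans isomer drawn)
Conditions: LiN(i-Pr)2, THF, −78 °C; then 3, −78 → −20 °C
Reagents that add atoms: none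
Why: Kinetic deprotonation of the enone at the α′-methylene (the future C10) and SN2 alkylation of the lithium enolate by the allylic bromide, the vinylic iodide being unreactive toward SN2. The new centre is not controlled and need not be, because it becomes planar again in step 4.

Step 4
Reactants: 5 (S)-carvone alkylated at C6 with a (Z)-3-iodoprop-2-enyl group
Product: 6 (S)-carvone bearing at C6 a methyl group trans and a (Z)-3-iodoprop-2-enyl group cis to the isopropenyl group
Conditions: LiN(i-Pr)2, THF, −78 °C; MeI, DMPU, −78 → 0 °C
Reagents that add atoms: iodomethane, CI
Why: Second α′-enolate alkylation creates the quaternary C10: the neighbouring isopropenyl group sits pseudoaxial in the enolate to avoid allylic strain, so iodomethane enters on the opposite face and the iodoallyl arm ends cis to isopropenyl, as ring A requires. Deprotonation at −78 °C with one equivalent of amide is faster than dehydroiodination of the Z-iodoalkene.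

Step 5
Reactants: 6 (S)-carvone bearing at C6 a methyl group and a (Z)-3-iodoprop-2-enyl group
Product: 7 cis-fused dienone (4aR,8aS)-2,5,5,8a-tetramethyl-4a,5,8,8a-tetrahydronaphthalen-1(4H)-one
Conditions: Pd(OAc)2 (10 mol %), PPh3 (20 mol %), HCO2Na, Bu4NCl, DMF, 80 °C
Reagents that add atoms: none
Why: Intramolecular reductive Heck reaction: oxidative addition of the alkenyl iodide to zerovalent palladium, 6-exo-trig carbopalladation of the 1,1-disubstituted alkene (C3–C4 bond, ring A), and formate reduction of the neopentyl alkylpalladium, which has no β-hydrogen, to the second C4 methyl group. The cis ring fusion is dictated by the cis arms set in step 4; C4 bears two methyls and is no stereocentre.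

Step 6
Reactants: 7 cis-fused dienone
Product: 8 cis-fused enone (4aR,8aS)-2,5,5,8a-tetramethyl-4a,5,6,7,8,8a-hexahydronaphthalen-1(4H)-one
Conditions: H2 (1 atm), RhCl(PPh3)3 (5 mol %), benzene–EtOH, 25 °C
Reagents that add atoms: none
Why: Homogeneous hydrogenation with RhCl(PPh3)3 saturates the cis-disubstituted ring A alkene and leaves the trisubstituted, conjugated C7=C8 bond, the same selectivity by which this catalyst reduces only the isopropenyl group of carvone.

Step 7
Reactants: 8 cis-fused enone
Product: 10 cis-decalin 6β-hydroxy-7-en-9-one, via trimethylsilyl dienol ether 9 (not isolated)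
Conditions: Me3SiOTf, Et3N, CH2Cl2, 0 °C; then 3-chloroperbenzoic acid, NaHCO3, CH2Cl2, −20 °C; aq. citric acid
Reagents that add atoms: 3-chloroperbenzoic acid, O=C(OO)c1cccc(Cl)c1
Why: Because C10 is quaternary, soft enolisation can only remove a γ-hydrogen (C6) and gives the linear silyl dienol ether; the peracid then attacks the less hindered terminal C6=C7 bond and not the tetrasubstituted C8=C9 bond, and collapse of the epoxide regenerates the enone with a C6 hydroxyl (vinylogous Rubottom oxidation). Attack anti to the quaternary C4 on C5 should give the 6β-alcohol.

Step 8
Reactants: 10 cis-decalin 6β-hydroxy-7-en-9-one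
Product: 11 cis-decalin 6β-(tert-butyldimethylsilyloxy)-7-en-9-one
Conditions: t-BuMe2SiOTf, 2,6-lutidine, CH2Cl2, 0 °C
Reagents that add atoms: tert-butyldimethylsilyl trifluoromethanesulfonate, CC(C)(C)[Si](C)(C)OS(=O)(=O)C(F)(F)F
Why: Silylation of a hindered secondary alcohol with the silyl triflate and a non-nucleophilic base. The ether masks the C6 oxygen against the organometallic and the hydride, and removes a free allylic 6-hydroxyl that would compete as a directing group in step 14.

Step 9
Reactants: 12 prop-2-yn-1-ol; 13 allyl bromide
Product: 14 allyl propargyl ether
Conditions: NaH, THF, 0 → 25 °C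
Reagents that add atoms: none
Why: Williamson ether synthesis: the sodium alkoxide of the propargylic alcohol displaces the allylic bromide by SN2.

Step 10
Reactants: 14 allyl propargyl ether
Product: 15 3-ethenyl-2,5-dihydrofuran
Conditions: RuCl2(PCy3)2(=CHPh) (first-generation Grubbs catalyst, 3 mol %), ethylene (1 atm), CH2Cl2, 25 °C
Reagents that add atoms: none
Why: Ring-closing enyne metathesis in the exo mode: the ruthenium carbene formed at the allyl terminus adds to the alkyne and the resulting vinylcarbene is released by ethylene, giving the five-membered 1-vinylcycloalkene. Ethylene keeps the catalyst turning over with a terminal alkyne.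

Step 11
Reactants: 15 3-ethenyl-2,5-dihydrofuran
Product: 17 2-(2,5-dihydrofuran-3-yl)ethanol, via B-alkyl-9-borabicyclononane adduct 16 (not isolated)
Conditions: 9-BBN (1.0 equiv), THF, 0 → 25 °C; then NaOH, H2O2, 0 °C
Reagents that add atoms: hydrogen peroxide, OO
Why: Hydroboration with the bulky dialkylborane occurs at the monosubstituted vinyl group, boron on the terminal carbon, far faster than at the trisubstituted ring alkene (as in the monohydroboration of 2-substituted butadienes). Oxidation with retention gives the primary homoallylic alcohol.

Step 12
Reactants: 17 2-(2,5-dihydrofuran-3-yl)ethanol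
Product: 18 3-(2-bromoethyl)-2,5-dihydrofuran
Conditions: CBr4, PPh3, CH2Cl2, 0 °C
Reagents that add atoms: tetrabromomethane, BrC(Br)(Br)Br
Why: Appel bromination of a primary alcohol under neutral conditions that do not disturb the allylic ether or move the ring double bond.

Step 13
Reactants: 18 3-(2-bromoethyl)-2,5-dihydrofuran; 11 cis-decalin 6β-(tert-butyldimethylsilyloxy)-7-en-9-one
Product: 20 tertiary allylic alcohol (9α-hydroxy-9β-[2-(2,5-dihydrofuran-3-yl)ethyl]-6β-silyloxy-7-ene), via Grignard reagent 19 (not isolated)
Conditions: Mg, THF, 40 °C; anhydrous CeCl3, THF, −78 °C; then 11, −78 → 0 °C; aq. NH4Cl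
Reagents that add atoms: none
Why: Magnesium insertion gives a homoallylic Grignard reagent, and transmetallation with CeCl3 to the less basic alkylcerium dichloride favours 1,2-addition to the hindered, enolisable enone. In the cis-decalin, ring A lies under the α face of ring B with the C10–C1 bond axial next to the carbonyl, so the nucleophile should enter from the convex β face and give the 9α-alcohol.

Step 14
Reactants: 20 tertiary allylic alcohol
Product: 21 7α,8α-epoxide of 20
Conditions: VO(acac)2 (5 mol %), t-BuOOH (1.2 equiv), CH2Cl2, 0 °C
Reagents that add atoms: tert-butyl hydroperoxide, CC(C)(C)OO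
Why: Hydroxyl-directed epoxidation: the vanadium alkoxide of the tertiary allylic 9α-alcohol delivers the peroxide oxygen to the same face of C7=C8, so the epoxide is α. Allylic alcohols react far faster than the bishomoallylic relationship that the same hydroxyl has to the side-chain alkene, which is also deactivated by its allylic ether oxygen.

Step 15
Reactants: 21 7α,8α-epoxide
Product: 22 8α,9α-diol with 6β-silyloxy group and 2-(2,5-dihydrofuran-3-yl)ethyl chain at C9
Conditions: LiEt3BH (3 equiv), THF, 0 → 50 °C; aq. NH4Cl
Reagents that add atoms: none
Why: SN2 opening of a trisubstituted epoxide by a trialkylborohydride takes place at the secondary carbon C7 with trans-diaxial geometry, leaving the epoxide oxygen on C8 as the tertiary 8α-alcohol. C8 keeps its configuration, so the diol is cis.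

Step 16
Reactants: 22 8α,9α-diol
Product: 23 bis-spiro ether with free 8α- and 14-hydroxyls
Conditions: K2OsO2(OH)4 (5 mol %), pyridine N-oxide (3 equiv), citric acid (0.75 equiv), Cu(OTf)2 (0.5 equiv), MeCN–aq. phosphate buffer (pH 6.5), 60 °C
Reagents that add atoms: pyridine N-oxide, [O-][n+]1ccccc1
Why: The cis-8α,9α-diol binds the dioxo core of hexavalent osmium as a five-membered cyclic diolate, a ligand exchange that citric acid and Cu(OTf)2 accelerate while keeping the medium mild enough for the silyl ether. O9 and one oxo ligand then add suprafacially across C13=C14 in an intramolecular [3+2] step, forming O9–C13 and C14–O on the same face; hydrolysis releases the 14-hydroxyl and tetravalent osmium, which pyridine N-oxide returns to the hexavalent state without reaching the octavalent level that would dihydroxylate the alkene intermolecularly. The closest known reaction type is the osmium-catalysed oxidative cyclisation of vicinal diols onto 4,5-alkenes to cis-2,5-disubstituted tetrahydrofurans. Ring C closes in the 5-exo-trig mode at C13; closure through O8 would need a six-membered ring and is not expected. C13 is controlled by the chelate: with O8 and O9 both on osmium, the tether can reach the alkene only in the folded arrangement that places C8 and C14 cis on the new ring, which is the configuration of the target. C14 follows from syn addition and is removed in step 17. The step needs chemoselectivity for a single alkene, which is why ring A was saturated in step 6, and it needs the hindered di-tertiary diol to chelate, which the cis α,α disposition set in steps 13–15 allows.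

Step 17
Reactants: 23 bis-spiro ether with free 8α- and 14-hydroxyls
Product: 24 bis-spiro ether C14 ketone with free 8α-hydroxyl
Conditions: Dess–Martin periodinane, NaHCO3, CH2Cl2, 25 °C
Reagents that add atoms: none
Why: Dess–Martin oxidation converts the secondary C14 carbinol to the ketone and cannot touch the tertiary 8-hydroxyl. It removes the C14 stereocentre and creates a ketone whose only enolisable position is C15.

Step 18
Reactants: 24 bis-spiro ether C14 ketone
Product: 26 8α-acetate C14 enol triflate (6β-silyl ether), via potassium alkoxide enol triflate 25 (not isolated)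
Conditions: KN(SiMe3)2 (2.2 equiv), THF, −78 °C; PhNTf2, −78 → −30 °C; then Ac2O, −30 → 0 °C
Reagents that add atoms: N-phenylbis(trifluoromethanesulfonimide), O=S(=O)(N(c1ccccc1)S(=O)(=O)C(F)(F)F)C(F)(F)F; acetic anhydride, CC(=O)OC(C)=O
Why: Two equivalents of base give the tertiary alkoxide and the potassium enolate, the latter necessarily toward C15 because C13 is quaternary; the triflimide sulfonylates the enolate oxygen but not a hindered tertiary alkoxide, which the anhydride then acetylates. The enol triflate is a masked form of the C14=C15 enol ether that tolerates acid and electrophilic oxidants.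

Step 19
Reactants: 26 8α-acetate C14 enol triflate (6β-silyl ether)
Product: 27 8α-acetate C14 enol triflate 6β-alcohol
Conditions: HF·pyridine, pyridine, THF, 0 → 25 °C
Reagents that add atoms: none
Why: Fluoride-mediated cleavage of the silyl ether under buffered acidic conditions, to which the tertiary acetate and the vinyl triflate are inert.

Step 20
Reactants: 27 8α-acetate C14 enol triflate 6β-alcohol
Product: 28 8α-acetate C14 enol triflate 6-ketone
Conditions: Dess–Martin periodinane, NaHCO3, CH2Cl2, 25 °C
Reagents that add atoms: none
Why: Dess–Martin oxidation of the secondary 6-alcohol under buffered, non-basic conditions, so that the β-acetoxy ketone does not lose acetate and C5 does not epimerise.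

Step 21
Reactants: 28 8α-acetate C14 enol triflate 6-ketone
Product: 31 7β-hydroxy-6-ketone 8α-acetate C14 enol triflate, via trimethylsilyl enol ether 29 (not isolated), via 7β-trimethylsilyloxy ketone 30 (not isolated)
Conditions: Me3SiOTf, Et3N, CH2Cl2, 0 °C; dimethyldioxirane, acetone–CH2Cl2, −78 °C; then aq. citric acid, THF, 0 °C
Reagents that add atoms: dimethyldioxirane, CC1(C)OO1
Why: Rubottom oxidation: amine-buffered silyl triflate enolises the ketone toward C7 (C5 is tertiary and flanked by the gem-dimethyl carbon), the dioxirane epoxidises the silyl enol ether far faster than the electron-poor enol triflate, and silyl migration followed by mild acid gives the α-ketol without a free enolate that would expel the 8-acetate. The oxidant should approach C6=C7 anti to the allylic C8–O bond of the 8α-acetate and away from ring A, that is from the β face, giving the 7β-alcohol trans to the acetate.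

Step 22
Reactants: 31 7β-hydroxy-6-ketone 8α-acetate C14 enol triflate
Product: 32 CNP0275274.1 (target)
Conditions: Pd(PPh3)4 (10 mol %), LiCl, Bu3SnH, THF, 25 → 50 °C
Reagents that add atoms: none
Why: Palladium-catalysed reduction of a vinyl triflate: oxidative addition to zerovalent palladium, chloride exchange, hydride transfer from the tin hydride and reductive elimination replace the triflate by hydrogen and unveil the C14=C15 enol ether under neutral conditions at the very end. Ring opening by β-alkoxide elimination is excluded because it would require an allene in a five-membered ring.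

## Compound list

1 | ethyl (Z)-3-iodoprop-2-enoate | CCOC(=O)/C=C\I | starting material
2 | (Z)-3-iodoprop-2-en-1-ol | OC/C=C\I | intermediate
3 | (Z)-3-bromo-1-iodoprop-1-ene | BrC/C=C\I | intermediate
4 | (S)-(+)-carvone | CC1=CC[C@@H](CC1=O)C(C)=C | starting material
5 | (S)-carvone alkylated at C6 with a (Z)-3-iodoprop-2-enyl group (trans epimer drawn) | CC1=CC[C@H](C(C)=C)[C@@H](C/C=C\I)C1=O | intermediate
6 | (S)-carvone bearing at C6 a methyl group trans and a (Z)-3-iodoprop-2-enyl group cis to isopropenyl | CC1=CC[C@H](C(C)=C)[C@](C)(C/C=C\I)C1=O | intermediate
7 | cis-fused dienone (4aR,8aS)-2,5,5,8a-tetramethyl-4a,5,8,8a-tetrahydronaphthalen-1(4H)-one | CC1=CC[C@@H]2C(C)(C)C=CC[C@]2(C)C1=O | intermediate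
8 | cis-fused enone (4aR,8aS)-2,5,5,8a-tetramethyl-4a,5,6,7,8,8a-hexahydronaphthalen-1(4H)-one | CC1=CC[C@@H]2C(C)(C)CCC[C@]2(C)C1=O | intermediate
9 | trimethylsilyl dienol ether of 8 (C9–OSiMe3, C8=C9, C6=C7; not isolated) | CC=1C=C[C@@H]2C(C)(C)CCC[C@]2(C)C=1O[Si](C)(C)C | intermediate
10 | cis-decalin 6β-hydroxy-7-en-9-one | CC1=C[C@@H](O)[C@@H]2C(C)(C)CCC[C@]2(C)C1=O | intermediate
11 | cis-decalin 6β-(tert-butyldimethylsilyloxy)-7-en-9-one | CC1=C[C@@H](O[Si](C)(C)C(C)(C)C)[C@@H]2C(C)(C)CCC[C@]2(C)C1=O | intermediate
12 | prop-2-yn-1-ol | C#CCO | starting material
13 | allyl bromide | C=CCBr | starting material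
14 | allyl propargyl ether | C=CCOCC#C | intermediate
15 | 3-ethenyl-2,5-dihydrofuran | C=CC1=CCOC1 | intermediate
16 | B-[2-(2,5-dihydrofuran-3-yl)ethyl]-9-borabicyclo[3.3.1]nonane (not isolated) | C1CC2CCCC(C1)B2CCC1=CCOC1 | intermediate
17 | 2-(2,5-dihydrofuran-3-yl)ethanol | OCCC1=CCOC1 | intermediate
18 | 3-(2-bromoethyl)-2,5-dihydrofuran | BrCCC1=CCOC1 | intermediate
19 | [2-(2,5-dihydrofuran-3-yl)ethyl]magnesium bromide (not isolated) | Br[Mg]CCC1=CCOC1 | intermediate
20 | tertiary allylic alcohol: 9α-hydroxy, 9β-[2-(2,5-dihydrofuran-3-yl)ethyl], 6β-silyloxy, C7=C8 | CC1=C[C@@H](O[Si](C)(C)C(C)(C)C)[C@@H]2C(C)(C)CCC[C@]2(C)[C@@]1(O)CCC1=CCOC1 | intermediate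
21 | 7α,8α-epoxide of 20 | C[C@@]12O[C@@H]1[C@@H](O[Si](C)(C)C(C)(C)C)[C@@H]3C(C)(C)CCC[C@]3(C)[C@@]2(O)CCC1=CCOC1 | intermediate
22 | cis-decalin 8α,9α-diol with 6β-silyloxy group and 2-(2,5-dihydrofuran-3-yl)ethyl chain at C9 (key-step precursor) | O[C@]1(C)C[C@@H](O[Si](C)(C)C(C)(C)C)[C@@H]2C(C)(C)CCC[C@]2(C)[C@@]1(O)CCC1=CCOC1 | intermediate
23 | bis-spiro ether with free 8α- and 14-hydroxyls (key-step product) | O[C@]1(C)C[C@@H](O[Si](C)(C)C(C)(C)C)[C@@H]2C(C)(C)CCC[C@]2(C)[C@@]12CC[C@@]1([C@@H](O)COC1)O2 | intermediate
24 | bis-spiro ether C14 ketone with free 8α-hydroxyl | O[C@]1(C)C[C@@H](O[Si](C)(C)C(C)(C)C)[C@@H]2C(C)(C)CCC[C@]2(C)[C@@]12CC[C@@]1(C(=O)COC1)O2 | intermediate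
25 | potassium 8-alkoxide of the C14 enol triflate (not isolated) | [K+].[O-][C@]1(C)C[C@@H](O[Si](C)(C)C(C)(C)C)[C@@H]2C(C)(C)CCC[C@]2(C)[C@@]12CC[C@@]1(C(OS(=O)(=O)C(F)(F)F)=COC1)O2 | intermediate
26 | 8α-acetate C14 enol triflate 6β-silyl ether | CC(=O)O[C@]1(C)C[C@@H](O[Si](C)(C)C(C)(C)C)[C@@H]2C(C)(C)CCC[C@]2(C)[C@@]12CC[C@@]1(C(OS(=O)(=O)C(F)(F)F)=COC1)O2 | intermediate
27 | 8α-acetate C14 enol triflate 6β-alcohol | CC(=O)O[C@]1(C)C[C@@H](O)[C@@H]2C(C)(C)CCC[C@]2(C)[C@@]12CC[C@@]1(C(OS(=O)(=O)C(F)(F)F)=COC1)O2 | intermediate
28 | 8α-acetate C14 enol triflate 6-ketone | CC(=O)O[C@]1(C)CC(=O)[C@@H]2C(C)(C)CCC[C@]2(C)[C@@]12CC[C@@]1(C(OS(=O)(=O)C(F)(F)F)=COC1)O2 | intermediate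
29 | C6 trimethylsilyl enol ether (C6=C7) of 28 (not isolated) | CC(=O)O[C@]1(C)C=C(O[Si](C)(C)C)[C@@H]2C(C)(C)CCC[C@]2(C)[C@@]12CC[C@@]1(C(OS(=O)(=O)C(F)(F)F)=COC1)O2 | intermediate
30 | 7β-trimethylsilyloxy-6-ketone (not isolated) | CC(=O)O[C@]1(C)[C@@H](O[Si](C)(C)C)C(=O)[C@@H]2C(C)(C)CCC[C@]2(C)[C@@]12CC[C@@]1(C(OS(=O)(=O)C(F)(F)F)=COC1)O2 | intermediate
31 | 7β-hydroxy-6-ketone 8α-acetate C14 enol triflate | CC(=O)O[C@]1(C)[C@@H](O)C(=O)[C@@H]2C(C)(C)CCC[C@]2(C)[C@@]12CC[C@@]1(C(OS(=O)(=O)C(F)(F)F)=COC1)O2 | intermediate
32 | CNP0275274.1: 8α-acetoxy-7β-hydroxy-9α,13;15,16-diepoxy-cis-labd-14-en-6-one | CC(=O)O[C@]1(C)[C@@H](O)C(=O)[C@@H]2C(C)(C)CCC[C@]2(C)[C@@]12CC[C@@]1(C=COC1)O2 | target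

## Step count and least certain steps

Total: 22 steps. Longest linear sequence: 18 steps (steps 1–8 and 13–22, counted from 1). The side chain takes four steps (9–12) and is joined in step 13.

**Step 16 (key step).** The most likely failure is that the hindered di-tertiary diol does not chelate osmium or that the catalyst does not turn over, because a tetrasubstituted carbon is being formed at a trisubstituted cyclic alkene; slow closure would leave room for silyl loss or intermolecular oxidation. Fallback, setting out from 22: dimethyldioxirane epoxidises the only alkene to the 13,14-epoxide F1 (formed together with its face isomer). Catalytic camphorsulfonic acid in CH2Cl2 then lets O9 open the epoxide at the tertiary C13 with inversion (5-exo), giving the 14-epimeric hydroxy ether F2 and the C13 epimer of 23, which must be separated. Dess–Martin oxidation of F2 gives 24, where the route is rejoined. The price is that C13 is no longer controlled by a chelate.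

**Step 21.** Two processes threaten it: attack of the oxidant from the α face (the conformation of ring B in the enol ether is not certain), and ionisation of the allylic tertiary acetate in 29 by the silyl triflate with loss of acetate to the 7-en-6-one. Fallback for the facial problem, setting out from 28 through the same enol ether 29: N-bromosuccinimide (THF, −78 °C) uses the α preference and gives the 7α-bromo ketone F3. HCO2Cs in DMF displaces bromide with inversion (SN2 next to a carbonyl; the cis 8α-acetate cannot participate) to the 7β-formate F4. KHCO3 in methanol removes the formyl group selectively and gives 31.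

**Step 15.** Hydride delivery at C7 may be too slow, because the carbon lies between the fully substituted C8 and the silyloxy-bearing C6 and must be approached from the β face; prolonged heating would risk silyl cleavage. Fallback, setting out from 21: sodium phenylselenide (PhSeSePh, NaBH4, EtOH), a much better nucleophile, opens the epoxide at C7 to the 7β-phenylselanyl diol F5; Bu3SnH with azobisisobutyronitrile in toluene at 80 °C then replaces selenium by hydrogen and gives 22.

**Step 13.** The bulky primary alkyl nucleophile may fail to add to the neopentyl ketone, with γ-deprotonation at C6 taking over. Fallback, setting out from 11: CH2=CHMgBr with CeCl3 adds the smaller vinyl group from the same face to give the 9-vinyl carbinol F6. 9-BBN hydroborates only the vinyl group to the alkylborane F7. Suzuki–Miyaura coupling (PdCl2(dppf), K3PO4, DMF–water) with 3-bromo-2,5-dihydrofuran F8 forms the C12–C13 bond and gives 20; F8 is made from commercial 2-(2,5-dihydrofuran-3-yl)-4,4,5,5-tetramethyl-1,3,2-dioxaborolane with CuBr2.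

**Step 5.** The alkenylpalladium may be reduced by formate before it cyclises, or the neopentyl palladium may rearrange through a cyclopropylcarbinyl intermediate; conjugate reduction of the enone is a further risk. Fallback, setting out from 4 and returning at 8:
- Fe(acac)3 and PhSiH3 with methyl acrylate (EtOH, 60 °C) convert the isopropenyl group by hydrogen-atom transfer and Giese addition into the gem-dimethyl ester F9.
- KOt-Bu in THF closes ring A by Dieckmann condensation to the enolised β-diketone F10.
- MeI and K2CO3 methylate C10 on the face away from the C4 quaternary carbon, giving the cis-fused 1,9-dione F11.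
- KN(SiMe3)2 and PhNTf2 convert the saturated C1 ketone to the enol triflate F12.
- Pd(PPh3)4, LiCl and Bu3SnH reduce it to the diene-one F13.
- H2 with RhCl(PPh3)3, as in step 6, gives 8.

## Further compounds

F1 | step 16 | 13,14-epoxide of 22 (face isomer that leads to the required C13 configuration) | O[C@]1(C)C[C@@H](O[Si](C)(C)C(C)(C)C)[C@@H]2C(C)(C)CCC[C@]2(C)[C@@]1(O)CC[C@]12COC[C@H]1O2
F2 | step 16 | 14-epimer of 23 (O9 and 14-OH trans on ring D) | O[C@]1(C)C[C@@H](O[Si](C)(C)C(C)(C)C)[C@@H]2C(C)(C)CCC[C@]2(C)[C@@]12CC[C@@]1([C@H](O)COC1)O2
F3 | step 21 | 7α-bromo-6-ketone 8α-acetate C14 enol triflate | CC(=O)O[C@]1(C)[C@H](Br)C(=O)[C@@H]2C(C)(C)CCC[C@]2(C)[C@@]12CC[C@@]1(C(OS(=O)(=O)C(F)(F)F)=COC1)O2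
F4 | step 21 | 7β-formyloxy-6-ketone 8α-acetate C14 enol triflate | CC(=O)O[C@]1(C)[C@@H](OC=O)C(=O)[C@@H]2C(C)(C)CCC[C@]2(C)[C@@]12CC[C@@]1(C(OS(=O)(=O)C(F)(F)F)=COC1)O2
F5 | step 15 | 7β-phenylselanyl-8α,9α-diol | O[C@]1(C)[C@@H]([Se]c2ccccc2)[C@@H](O[Si](C)(C)C(C)(C)C)[C@@H]3C(C)(C)CCC[C@]3(C)[C@@]1(O)CCC1=CCOC1
F6 | step 13 | 9α-hydroxy-9β-vinyl-6β-silyloxy-7-ene | CC1=C[C@@H](O[Si](C)(C)C(C)(C)C)[C@@H]2C(C)(C)CCC[C@]2(C)[C@@]1(O)C=C
F7 | step 13 | B-alkyl-9-borabicyclo[3.3.1]nonane adduct of F6 (boron on C12) | CC1=C[C@@H](O[Si](C)(C)C(C)(C)C)[C@@H]2C(C)(C)CCC[C@]2(C)[C@@]1(O)CCB1C2CCCC1CCC2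
F8 | step 13 | 3-bromo-2,5-dihydrofuran | BrC1=CCOC1
F9 | step 5 | methyl 4-methyl-4-[(1S)-4-methyl-5-oxocyclohex-3-en-1-yl]pentanoate | CC1=CC[C@@H](CC1=O)C(C)(C)CCC(=O)OC
F10 | step 5 | enolised bicyclic β-diketone (C1 enol, C9 ketone, C7=C8) | CC1=CC[C@@H]2C(C)(C)CCC(O)=C2C1=O
F11 | step 5 | cis-fused 10-methyl-1,9-dione (C7=C8) | CC1=CC[C@@H]2C(C)(C)CCC(=O)[C@]2(C)C1=O
F12 | step 5 | C1 enol triflate (C1=C2) of F11 | CC1=CC[C@@H]2C(C)(C)CC=C(OS(=O)(=O)C(F)(F)F)[C@]2(C)C1=O
F13 | step 5 | cis-fused 1,7-dien-9-one | CC1=CC[C@@H]2C(C)(C)CC=C[C@]2(C)C1=O
A1 | alternative 1 | 2,6-dimethyl-1,4-benzoquinone | CC1=CC(=O)C=C(C)C1=O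
A2 | alternative 1 | 4-methylpenta-1,3-diene | C=CC=C(C)C
A3 | alternative 1 | cis-fused ene-dione with all carbons of rings A and B | CC1=CC(=O)[C@@H]2C(C)(C)C=CC[C@]2(C)C1=O
A4 | alternative 2 | methyl (6Z)-7,11-dimethyl-3-oxododeca-6,10-dienoate | COC(=O)CC(=O)CC/C=C(C)\CCC=C(C)C
A5 | alternative 2 | cis-fused bicyclic β-keto ester (C8 ketone, C9 ester) | O=C1CC[C@@H]2C(C)(C)CCC[C@]2(C)[C@H]1C(=O)OC
A6 | alternative 3 | 6-ethenyl-1,3,5,5-tetramethylbicyclo[2.2.2]oct-2-en-6-ol 7,8-acetonide (vinyl syn to the alkene bridge) | C=C[C@]1(O)C(C)(C)[C@@H]2C(C)=C[C@@]1(C)[C@H]3OC(C)(C)O[C@@H]23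
A7 | alternative 3 | cis-decalin with C3 ketone, C8=C9 alkene and C6/C7 acetonide | CC1=C[C@@]2(C)CCC(=O)C(C)(C)[C@H]2[C@@H]3OC(C)(C)O[C@H]13
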